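**Retrosynthetic overview**
Target numbering (as a cyclohexanol): C1 = C(CH3)OH, C2 = CH carrying the hydroxymethylpentenyl chain, C3 = quaternary C(CH3)(homoprenyl), C4 = CHBr, C5–C6 = CH2CH2. The enabling feature is that the two heteroatom-bearing ring carbons C1 and C4 stand 1,4 (O and Br cis) and are spanned by the bare C5–C6 unit. This is the retron of a 2-oxyfuran (furan C5 = C1, furan C2 = C4) plus a two-carbon dienophile.
Key disconnection C4–C5 plus C6–C1: asymmetric Diels–Alder addition of 3,5-dimethyl-2-(trimethylsilyloxy)furan (a cheap heteroarene, dearomatised) to an acrylimide whose acyl group is a removable activator.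
Ring order: a temporary 7-oxanorbornene forms first, and its oxygen bridge breaks in the same flask. This leaves the only ring of the target as a 4-hydroxycyclohex-2-enone.
Stereochemical relay from C1: alkoxide-directed conjugate addition sets C2, enolate alkylation anti to that chain sets C3, and hindered hydride followed by Appel inversion sets C4.
The remote carbinol centre is bought with (S)-linalool, which is trimmed by one carbon to an iodide (ozonolysis, oxidation, iododecarboxylation).

Key step: step 3

Assumption: (S)-(+)-linalool is bought in high enantiomeric purity, and the (R,R) ligand is assigned by analogy with the usual sense of Cu(box)–acrylimide cycloadditions (its antipode would be used if the sense proved opposite).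

Step 1
Reactants: 1 α-angelica lactone (5-methylfuran-2(3H)-one)
Product: 3 3,5-dimethylfuran-2(3H)-one (racemic), via lithium furanolate 2 (not isolated)
Conditions: LiN(i-Pr)2, THF, −78 °C; CH3I, −78 to 0 °C
Reagents that add atoms: iodomethane, CI
Why: Deprotonation gives the aromatic furanolate, which is methylated at the α-carbon (dienolate α-alkylation), and the new stereocentre is irrelevant because step 2 flattens it.

Step 2
Reactants: 3 3,5-dimethylfuran-2(3H)-one
Product: 4 (3,5-dimethylfuran-2-yl)oxy(trimethyl)silane
Conditions: Me3SiOTf, Et3N, Et2O, 0 °C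
Reagents that add atoms: trimethylsilyl triflate, C[Si](C)(C)OS(=O)(=O)C(F)(F)F
Why: Soft enolisation and O-silylation of the butenolide aromatise the ring to the 2-silyloxyfuran (silyl dienol ether formation).

Step 3
Reactants: 4 (3,5-dimethylfuran-2-yl)oxy(trimethyl)silane; 5 3-acryloyl-1,3-oxazolidin-2-one
Product: 8 3-{[(5R)-5-hydroxy-3,5-dimethyl-2-oxocyclohex-3-en-1-yl]carbonyl}-1,3-oxazolidin-2-one (epimers/enol at C1 of the ring), via oxanorbornene cycloadduct 6 (not isolated), via ring-opened silyl ether 7 (not isolated)
Conditions: [Cu((R,R)-t-Bu-box)](SbF6)2 (10 mol %), 4 Å molecular sieves, CH2Cl2, −78 to −40 °C, no protic additive; then 10 % aq citric acid, THF, 0 °C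
Reagents that add atoms: none
Why: Proposed new method: C5 of the electron-rich silyloxyfuran attacks the CH2 terminus of the s-cis acrylimide chelated to divalent copper, and the nascent enolate carbon closes on furan C2, a strongly asynchronous [4π+2π] Diels–Alder addition that makes both ring bonds in one event and gives 6. The six-membered carbocycle is closed suprafacially as part of the 7-oxanorbornene (in the stepwise limit a 6-(enolexo)-exo-trig attack of the enolate on the silyloxycarbenium carbon), after which the bridgehead silyl ketal collapses with a 1,3 O-to-O silyl shift, breaking the temporary oxygen bridge irreversibly and unveiling enone 7. The closest known reactions are the Cu(box)-catalysed Diels–Alder reaction of furan with this acrylimide, the Cu(box)-catalysed vinylogous Mukaiyama–Michael addition of 2-silyloxyfurans to acyl oxazolidinones and the spontaneous bridge opening of cycloadducts of 2-heteroatom-substituted furans; new is their union, favoured by leaving out the protic additive that otherwise releases the open Michael adduct. The one lasting stereocentre, the carbinol carbon, is set by the catalyst, whose tert-butyl groups shield one dienophile face while the endo approach decides which furan face is used; the ketal bridgehead becomes the carbonyl carbon, and the carbon between the two carbonyl groups is epimerisable and is cleared in step 4. The step needs regioselectivity, secured by the silyloxy donor that places the largest HOMO coefficient on the methyl-bearing C5 so that it pairs with the acceptor CH2, and it needs a single endo/exo mode because the two modes consume opposite furan faces. Aromatisation of the product is blocked because the carbinol carbon is quaternary.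

Step 4
Reactants: 8 3-{[(5R)-5-hydroxy-3,5-dimethyl-2-oxocyclohex-3-en-1-yl]carbonyl}-1,3-oxazolidin-2-one
Product: 10 (4R)-4-hydroxy-2,4-dimethylcyclohex-2-en-1-one, via β-keto acid 9 (not isolated)
Conditions: LiOH, THF–H2O, 0 °C; then 1 M HCl to pH 3, 35 °C
Reagents that add atoms: none
Why: Hydroxide cleaves the exocyclic imide carbonyl and the freed β-keto acid loses CO2 through the usual cyclic transition state (imide hydrolysis and β-keto acid decarboxylation), which removes the activating group without touching the carbinol centre.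

Step 5
Reactants: 11 (S)-(+)-linalool
Product: 12 {[(3S)-3,7-dimethylocta-1,6-dien-3-yl]oxy}(triethyl)silane
Conditions: Et3SiOTf, 2,6-lutidine, CH2Cl2, −78 to 0 °C
Reagents that add atoms: triethylsilyl triflate, CC[Si](CC)(CC)OS(=O)(=O)C(F)(F)F
Why: Silyl triflate silylation protects the hindered tertiary allylic alcohol, and its stereocentre is bought and only carried on.

Step 6
Reactants: 12 {[(3S)-3,7-dimethylocta-1,6-dien-3-yl]oxy}(triethyl)silane
Product: 14 (4S)-4-methyl-4-(triethylsilyloxy)hex-5-enal, via secondary ozonide 13 (not isolated)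
Conditions: O3 (1 equiv, Sudan Red 7B end point), CH2Cl2, −78 °C; then Me2S
Reagents that add atoms: ozone, [O-][O+]=O
Why: Chemoselective ozonolysis works because the electron-rich trisubstituted alkene reacts far faster than the hindered monosubstituted vinyl group, and reductive work-up gives the aldehyde.

Step 7
Reactants: 14 (4S)-4-methyl-4-(triethylsilyloxy)hex-5-enal
Product: 15 (4S)-4-methyl-4-(triethylsilyloxy)hex-5-enoic acid
Conditions: NaClO2, NaH2PO4, 2-methylbut-2-ene, t-BuOH–H2O, rt
Reagents that add atoms: sodium chlorite, [Na+].[O-]Cl=O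
Why: Pinnick oxidation converts the aldehyde to the acid under buffered conditions that spare the vinyl group and the silyl ether.

Step 8
Reactants: 15 (4S)-4-methyl-4-(triethylsilyloxy)hex-5-enoic acid
Product: 16 {[(3S)-5-iodo-3-methylpent-1-en-3-yl]oxy}(triethyl)silane
Conditions: PhI(OAc)2, I2, cyclohexane, hν, reflux
Reagents that add atoms: iodine, II
Why: Hunsdiecker-type iododecarboxylation through the acyl hypoiodite removes the one surplus carbon, and the primary radical should be trapped by iodine faster than it can close in the slow 4-exo or 5-endo mode.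

Step 9
Reactants: 10 (4R)-4-hydroxy-2,4-dimethylcyclohex-2-en-1-one; 16 {[(3S)-5-iodo-3-methylpent-1-en-3-yl]oxy}(triethyl)silane
Product: 20 (3S,4R)-2,4-dimethyl-3-[(3S)-3-methyl-3-(triethylsilyloxy)pent-4-en-1-yl]-1,4-bis(trimethylsilyloxy)cyclohex-1-ene, via Grignard reagent 17 (not isolated), via sodium alkoxide 18 (not isolated), via magnesium enolate 19 (not isolated)
Conditions: 16, Mg, Et2O, reflux; 10, NaH, THF, 0 °C; combine, −78 to −20 °C; then Me3SiCl, Et3N, −78 °C to rt
Reagents that add atoms: chlorotrimethylsilane, C[Si](C)(C)Cl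
Why: In this alkoxide-directed (ligand-assisted) conjugate addition of a Grignard reagent to a 4-oxidoenone the alkoxide binds magnesium and delivers the alkyl group to the neighbouring β-carbon from its own face, so the chain ends cis to the oxygen, and silylation fixes the enolate regiochemistry and masks the tertiary alcohol.

Step 10
Reactants: 21 5-bromo-2-methylpent-2-ene
Product: 22 5-iodo-2-methylpent-2-ene
Conditions: NaI, acetone, reflux
Reagents that add atoms: sodium iodide, [Na+].[I-]
Why: The Finkelstein reaction is driven by precipitation of NaBr and supplies the more reactive alkylating agent.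

Step 11
Reactants: 20 (3S,4R)-2,4-dimethyl-3-[(3S)-3-methyl-3-(triethylsilyloxy)pent-4-en-1-yl]-1,4-bis(trimethylsilyloxy)cyclohex-1-ene; 22 5-iodo-2-methylpent-2-ene
Product: 24 (2S,3S,4R)-2,4-dimethyl-2-(4-methylpent-3-en-1-yl)-3-[(3S)-3-methyl-3-(triethylsilyloxy)pent-4-en-1-yl]-4-(trimethylsilyloxy)cyclohexan-1-one, via lithium enolate 23 (not isolated)
Conditions: CH3Li, THF, 0 °C; then 22, HMPA, −78 °C to rt
Reagents that add atoms: none
Why: Regiospecific release of the lithium enolate from the silyl enol ether and its C-alkylation build the quaternary centre, because A(1,2) strain with the vinylic methyl holds the neighbouring chain pseudoaxial and the iodide therefore enters from the opposite face, homoprenyl trans and methyl cis to that chain.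

Step 12
Reactants: 24 (2S,3S,4R)-2,4-dimethyl-2-(4-methylpent-3-en-1-yl)-3-[(3S)-3-methyl-3-(triethylsilyloxy)pent-4-en-1-yl]-4-(trimethylsilyloxy)cyclohexan-1-one
Product: 25 (1R,2S,3S,4R)-2,4-dimethyl-2-(4-methylpent-3-en-1-yl)-3-[(3S)-3-methyl-3-(triethylsilyloxy)pent-4-en-1-yl]-4-(trimethylsilyloxy)cyclohexan-1-ol
Conditions: LiBH(s-Bu)3, THF, −78 °C; then NaOH, H2O2, 0 °C
Reagents that add atoms: none
Why: As with 2,2-dialkylcyclohexanones in general, the bulky trialkylborohydride avoids the two axial hydrogens of the lower face and attacks equatorially, so the axial alcohol, trans to the C4 oxygen, should result (diastereoselective ketone reduction).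

Step 13
Reactants: 25 (1R,2S,3S,4R)-2,4-dimethyl-2-(4-methylpent-3-en-1-yl)-3-[(3S)-3-methyl-3-(triethylsilyloxy)pent-4-en-1-yl]-4-(trimethylsilyloxy)cyclohexan-1-ol
Product: 26 (1R,2S,3S,4S)-4-bromo-1,3-dimethyl-3-(4-methylpent-3-en-1-yl)-2-[(3S)-3-methyl-3-(triethylsilyloxy)pent-4-en-1-yl]-1-(trimethylsilyloxy)cyclohexane
Conditions: CBr4, P(n-C8H17)3, toluene, 70 °C
Reagents that add atoms: tetrabromomethane, BrC(Br)(Br)Br
Why: In the Appel reaction bromide displaces the axial alkoxyphosphonium group with inversion to give the equatorial bromide cis to the C1 oxygen, while the two silyl ethers keep the tertiary alcohols from ionising and block transannular ether formation.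

Step 14
Reactants: 26 (1R,2S,3S,4S)-4-bromo-1,3-dimethyl-3-(4-methylpent-3-en-1-yl)-2-[(3S)-3-methyl-3-(triethylsilyloxy)pent-4-en-1-yl]-1-(trimethylsilyloxy)cyclohexane
Product: 27 (1R,2S,3S,4S)-4-bromo-2-[(3S)-3-hydroxy-3-methylpent-4-en-1-yl]-1,3-dimethyl-3-(4-methylpent-3-en-1-yl)cyclohexan-1-ol (target)
Conditions: HF·pyridine, pyridine, THF, 0 °C to rt
Reagents that add atoms: none
Why: Buffered fluoride desilylation frees both tertiary alcohols and should leave the equatorial bromide (no antiperiplanar hydrogen) and the acid-sensitive allylic alcohol untouched.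

**Compound list**
1 | α-angelica lactone (5-methylfuran-2(3H)-one) | CC1=CCC(=O)O1 | starting material
2 | lithium 5-methylfuran-2-olate | Cc1ccc([O-])o1.[Li+] | intermediate
3 | 3,5-dimethylfuran-2(3H)-one (racemic) | CC1=CC(C)C(=O)O1 | intermediate
4 | (3,5-dimethylfuran-2-yl)oxy(trimethyl)silane | Cc1cc(C)c(O[Si](C)(C)C)o1 | intermediate
5 | 3-acryloyl-1,3-oxazolidin-2-one | C=CC(=O)N1CCOC1=O | starting material
6 | 3-{[(1R,2R,4R)-4,6-dimethyl-1-(trimethylsilyloxy)-7-oxabicyclo[2.2.1]hept-5-en-2-yl]carbonyl}-1,3-oxazolidin-2-one (endo) | C1=C(C)[C@]2(O[Si](C)(C)C)[C@H](C(=O)N3CCOC3=O)C[C@@]1(C)O2 | intermediate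
7 | 3-{[(5R)-3,5-dimethyl-2-oxo-5-(trimethylsilyloxy)cyclohex-3-en-1-yl]carbonyl}-1,3-oxazolidin-2-one | C1=C(C)C(=O)C(C(=O)N2CCOC2=O)C[C@@]1(C)O[Si](C)(C)C | intermediate
8 | 3-{[(5R)-5-hydroxy-3,5-dimethyl-2-oxocyclohex-3-en-1-yl]carbonyl}-1,3-oxazolidin-2-one | C1=C(C)C(=O)C(C(=O)N2CCOC2=O)C[C@@]1(C)O | intermediate
9 | (5R)-5-hydroxy-3,5-dimethyl-2-oxocyclohex-3-ene-1-carboxylic acid | C1=C(C)C(=O)C(C(=O)O)C[C@@]1(C)O | intermediate
10 | (4R)-4-hydroxy-2,4-dimethylcyclohex-2-en-1-one | C1=C(C)C(=O)CC[C@@]1(C)O | intermediate
11 | (S)-(+)-linalool | C=C[C@@](C)(O)CCC=C(C)C | starting material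
12 | {[(3S)-3,7-dimethylocta-1,6-dien-3-yl]oxy}(triethyl)silane | C=C[C@@](C)(O[Si](CC)(CC)CC)CCC=C(C)C | intermediate
13 | secondary ozonide (3,3-dimethyl-1,2,4-trioxolane carrying the (3S)-3-methyl-3-(triethylsilyloxy)pent-4-enyl group at C5) | C=C[C@@](C)(O[Si](CC)(CC)CC)CCC1OOC(C)(C)O1 | intermediate
14 | (4S)-4-methyl-4-(triethylsilyloxy)hex-5-enal | C=C[C@@](C)(O[Si](CC)(CC)CC)CCC=O | intermediate
15 | (4S)-4-methyl-4-(triethylsilyloxy)hex-5-enoic acid | C=C[C@@](C)(O[Si](CC)(CC)CC)CCC(=O)O | intermediate
16 | {[(3S)-5-iodo-3-methylpent-1-en-3-yl]oxy}(triethyl)silane | C=C[C@@](C)(O[Si](CC)(CC)CC)CCI | intermediate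
17 | [(3S)-3-methyl-3-(triethylsilyloxy)pent-4-en-1-yl]magnesium iodide | C=C[C@@](C)(O[Si](CC)(CC)CC)CC[Mg]I | intermediate
18 | sodium (1R)-1,3-dimethyl-4-oxocyclohex-2-en-1-olate | C1=C(C)C(=O)CC[C@@]1(C)[O-].[Na+] | intermediate
19 | magnesium enolate / sodium alkoxide of the conjugate adduct | C=C[C@@](C)(O[Si](CC)(CC)CC)CC[C@H]1C(C)=C(O[Mg]I)CC[C@@]1(C)[O-].[Na+] | intermediate
20 | (3S,4R)-2,4-dimethyl-3-[(3S)-3-methyl-3-(triethylsilyloxy)pent-4-en-1-yl]-1,4-bis(trimethylsilyloxy)cyclohex-1-ene | C=C[C@@](C)(O[Si](CC)(CC)CC)CC[C@H]1C(C)=C(O[Si](C)(C)C)CC[C@@]1(C)O[Si](C)(C)C | intermediate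
21 | 5-bromo-2-methylpent-2-ene | CC(C)=CCCBr | starting material
22 | 5-iodo-2-methylpent-2-ene | CC(C)=CCCI | intermediate
23 | lithium enolate from 20 | C=C[C@@](C)(O[Si](CC)(CC)CC)CC[C@H]1C(C)=C([O-])CC[C@@]1(C)O[Si](C)(C)C.[Li+] | intermediate
24 | (2S,3S,4R)-2,4-dimethyl-2-(4-methylpent-3-en-1-yl)-3-[(3S)-3-methyl-3-(triethylsilyloxy)pent-4-en-1-yl]-4-(trimethylsilyloxy)cyclohexan-1-one | C=C[C@@](C)(O[Si](CC)(CC)CC)CC[C@H]1[C@](C)(CCC=C(C)C)C(=O)CC[C@@]1(C)O[Si](C)(C)C | intermediate
25 | (1R,2S,3S,4R)-configured axial alcohol from 24 | C=C[C@@](C)(O[Si](CC)(CC)CC)CC[C@H]1[C@](C)(CCC=C(C)C)[C@H](O)CC[C@@]1(C)O[Si](C)(C)C | intermediate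
26 | bis-silyl ether of the target, (1R,2S,3S,4S) | C=C[C@@](C)(O[Si](CC)(CC)CC)CC[C@H]1[C@](C)(CCC=C(C)C)[C@@H](Br)CC[C@@]1(C)O[Si](C)(C)C | intermediate
27 | (1R,2S,3S,4S)-4-bromo-2-[(3S)-3-hydroxy-3-methylpent-4-en-1-yl]-1,3-dimethyl-3-(4-methylpent-3-en-1-yl)cyclohexan-1-ol | C=C[C@@](C)(O)CC[C@H]1[C@](C)(CCC=C(C)C)[C@@H](Br)CC[C@@]1(C)O | target

Total step count: 14. Longest linear sequence: 9 steps (1, 2, 3, 4, 9, 11, 12, 13, 14). The linalool branch (5, 6, 7, 8, 9, 11, 12, 13, 14) is equally long.

**Steps most likely to fail**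

Step 3. Silyl transfer to the copper enolate may outrun carbon–carbon ring closure, so that the reaction stops after the first bond. An exo approach or a silyl-cation background reaction may also erode the facial selectivity. The fallback sets out from 4 and 5 and makes the two bonds in two known operations.
- The same catalyst in the presence of (CF3)2CHOH (the established vinylogous Mukaiyama–Michael mode) should give the butenolide imide 3-{3-[(2R)-2,4-dimethyl-5-oxo-2,5-dihydrofuran-2-yl]propanoyl}-1,3-oxazolidin-2-one F1, which can be recrystallised to raise its optical purity.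
- LiN(SiMe3)2 (2 equiv, THF, −78 to 0 °C) then forms the imide enolate, which acylates itself on the lactone carbonyl and expels the tertiary alkoxide. This is a Dieckmann-type closure driven by the β-dicarbonyl enolate.
- After acidic work-up the route is rejoined at 8.

Step 13. The carbinol carbon is neopentyl-like, so substitution may be slower than E2 elimination towards the ring CH2, than a 1,2-shift of the antiperiplanar axial methyl group after ionisation, or than loss of a silyl ether followed by transannular ether formation. The fallback sets out from 25 and separates activation from displacement.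
- ClCH2SO2Cl and pyridine at 0 °C should give the isolable chloromethanesulfonate of 25 F2, a small and very reactive nucleofuge made without heat or phosphonium ion pairs.
- This is then displaced by dissociated bromide (LiBr, DMPU, 40 to 50 °C) with inversion, and the route is rejoined at 26.

Step 11. C-alkylation of the hindered tetrasubstituted enolate by an unactivated primary iodide may be so slow that proton transfer between enolate and product, O-alkylation or alkylation at the other α-carbon take over. The fallback sets out from 20 and uses a much more reactive carbon electrophile.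
- A Mukaiyama–Michael addition of the silyl enol ether to acrolein (catalytic Sc(OTf)3, CH2Cl2, −78 °C), with the same anti approach, should give the keto aldehyde 3-{(1S,2S,3R)-1,3-dimethyl-2-[(3S)-3-methyl-3-(triethylsilyloxy)pent-4-en-1-yl]-6-oxo-3-(trimethylsilyloxy)cyclohexyl}propanal F3.
- Its aldehyde alone reacts with Ph3P=C(CH3)2 (Wittig olefination, THF, −78 to 0 °C) to complete the homoprenyl group, and the route is rejoined at 24.

**Further compounds**
F1 | step 3 | 3-{3-[(2R)-2,4-dimethyl-5-oxo-2,5-dihydrofuran-2-yl]propanoyl}-1,3-oxazolidin-2-one | O=C1OCCN1C(=O)CC[C@@]2(C)OC(=O)C(C)=C2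
F2 | step 13 | chloromethanesulfonate of 25 | C=C[C@@](C)(O[Si](CC)(CC)CC)CC[C@H]1[C@](C)(CCC=C(C)C)[C@H](OS(=O)(=O)CCl)CC[C@@]1(C)O[Si](C)(C)C
F3 | step 11 | 3-{(1S,2S,3R)-1,3-dimethyl-2-[(3S)-3-methyl-3-(triethylsilyloxy)pent-4-en-1-yl]-6-oxo-3-(trimethylsilyloxy)cyclohexyl}propanal | C=C[C@@](C)(O[Si](CC)(CC)CC)CC[C@H]1[C@](C)(CCC=O)C(=O)CC[C@@]1(C)O[Si](C)(C)C
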